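An easy step comes first: I take the base-ten logarithm of bis adduct over single product and call it the log odds, so that the share asked for, the selectivity, becomes a distance in decades.

| flask | substrate | reagent | remark | time |
|---|---|---|---|---|
| Saturday's | 0.25 M | 0.375 M | run made earlier |  |
| Wednesday's | 0.12 M | 0.375 M | run made earlier |  |
| Thursday's | 0.50 M | 0.375 M | run made earlier |  |
| north-west | 0.25 M (fed, over 2.5 min) | 0.375 M | all else is in the flask from the start; the feed brings no volume worth counting | 3.0 min |
| south-east | 0.25 M | 0.375 M | everything together at the start | 3.0 min |
| north | 0.25 M | 0.375 M (fed, over 2.5 min) | all else is in the flask from the start; the feed brings no volume worth counting | 3.0 min |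

Saturday's run (percent of the substrate charged)

| time / min | single product / % | bis adduct / % | substrate / % |
|---|---|---|---|
| 0.250 | 43 | 20 | 25 |
| 0.417 | 37 | 23 | 16 |
| 0.667 | 34 | 32 | 6 |
| 1.00 | 31 | 35 | 4 |
| 2.00 | 24 | 38 | 0 |
| 3.00 | 22 | 42 | 0 |

Wednesday's run (percent of the substrate charged)

| time / s | single product / % | bis adduct / % | substrate / % |
|---|---|---|---|
| 10.0 | 48 | 18 | 31 |
| 15.0 | 49 | 25 | 21 |
| 25.0 | 42 | 38 | 13 |
| 40.0 | 37 | 48 | 6 |
| 60.0 | 26 | 60 | 1 |
| 120 | 14 | 75 | 3 |

Thursday's run (percent of the substrate charged)

| time / s | single product / % | bis adduct / % | substrate / % |
|---|---|---|---|
| 10.0 | 33 | 6 | 41 |
| 20.0 | 27 | 12 | 25 |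
| 40.0 | 19 | 10 | 17 |
| 60.0 | 15 | 7 | 10 |
| 80.0 | 16 | 13 | 11 |
| 120 | 9 | 13 | 3 |

(each reading ± 2 percentage points)

- percent here means substrate units held: one side product counts as two
- what is said of released group includes crystals
- crystals is a solid; its amount is given per volume of the solution
- what may be going on: substrate + single product -> side product; substrate + reagent -> single product + released group; crystals <-> released group; reagent + single product -> bis adduct + released group; 2 reagent -> homo dimer

- the best flask by share of single product in single product plus bis adduct; "all alike" if 1.5 percentage points covers them all (north-west / south-east / north / all alike)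
- share of single product in single product plus bis adduct at the end, north-west
- share of single product in single product plus bis adduct at the end, south-east
- share of single product in single product plus bis adduct at the end, north

At the last readings, Saturday's run, with 1.50 equivalents of reagent, reads 0.281, and Wednesday's, with 3.12, reads 0.729. That gives 1.41, the climb: decades of log odds gained per decade of charged reagent-to-substrate ratio. It is a reading, with a scatter of 2 percentage points behind it, and the two readings stand at 3.00 min and 120 s, so the time differs as well as the ratio. Thursday's run, at 0.750 equivalents, reads 0.160, so the slope below Saturday's ratio reads 0.402, less than the 1.41 above it, and I carry the upper value upward from Saturday's ratio.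

South-east repeats Saturday's recipe. Turned round, the question is what a fed flask needs in order to beat it: log odds under 0.281. North-west, counting charges, has 3.00 equivalents at the midpoint of its feed, which the climb puts 0.424 decades too high. North stays under 1.50 equivalents until its feed ends, but Thursday's substrate-rich run keeps 25.0 % of its substrate outside side product at its last reading, less than Saturday's 64.0 % at its own, so I expect north to lose substrate to side product early in its feed and its later reagent to turn single product into bis adduct. So I commit to south-east.

The forecast names north-west, with 38 %, 35 % and 23 % for north-west, south-east and north, expecting in north-west that “dimer loss starves the reagent”.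

The flask gives south-east: 32.1 % for north-west, 35.9 % for south-east, 24.5 % for north. North-west ends with 34 % of its substrate and 0.27 % of its reagent left. South-east's log odds are 0.252 and north-west's 0.325, and through the climb north-west's match a batch at 1.69 equivalents.

    substrate + single product → side product (k = 0.150 /M/s)
    substrate + reagent → single product + released group (k = 0.410 /M/s)
    crystals ⇌ released group, rate k3*(cs3 - [released group]) while solid is left; crystals form when [released group] > cs3 (solubility = 0.160 M, k = 0.800 /s)
    reagent + single product → bis adduct + released group (k = 0.190 /M/s)
    2 reagent → homo dimer (k = 0.0390 /M/s)

A flask like south-east with 0.94 M of reagent should climb to 0.813, a share of 13.3 %. It gives 2.52 %, lower than the climb said, with 87.6 % as bis adduct.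

All runs were generated by integration on assumed constants; scatter was added.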